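**Late times.** Late in each run I expect the substrate to have become product, so I start from that end, with these flasks:

all flasks: left-handed substrate 0.050 M; solid reagent 2.20 equiv; right-handed substrate 0.050 M; time 4.0 d

| charge | free catalyst |
|---|---|
| ochre | 0.21 mol% |
| grey | 0.25 mol% |
| green | 0.3 mol% |

    partner + free catalyst + left-handed substrate → free catalyst + left-handed product (k1 = 40100 M⁻² h⁻¹)
    partner + free catalyst + right-handed substrate → free catalyst + right-handed product (k2 = 8380 M⁻² h⁻¹)
    left-handed substrate ⇌ right-handed substrate (k3 = 1.08 h⁻¹)
    partner + free catalyst → spent catalyst (k4 = 0.435 M⁻¹ h⁻¹)
    solid reagent ⇌ partner, rate k5*(cs5 - [partner]) while solid is left; crystals form when [partner] > cs5 (cs5 = 19 mM, k5 = 0.127 h⁻¹)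

- free catalyst is single-handed; left-handed substrate and right-handed substrate are mirror images of each other, charged as a racemate, each of them at the stated concentration
- solid, in amounts per volume of the solution: solid reagent
- at the start none of the solid reagent is in solution
- run time (ochre): 4.0 d

- which of the two there is more of at the end, ochre (right-handed product / left-handed product)
- which of the two there is more of at the end, grey (right-handed product / left-handed product)
- which of the two there is more of at the end, green (right-handed product / left-handed product)
- final left-handed product, as a percentage of the left-handed substrate and right-handed substrate together charged, in ochre
- final left-handed product, as a percentage of the left-handed substrate and right-handed substrate together charged, in grey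
- final left-handed product, as a percentage of the left-handed substrate and right-handed substrate together charged, in green

**The share.** Both hands meet the same partner and free catalyst, so while the substrate stays racemic the left-handed share of product is k1/(k1+k2), 82.7%, from a selectivity factor of 4.79. That puts left-handed product ahead in each flask. Its yield is this share times one less r, where r is the substrate remainder, so r is the correction I compute.

**The remainder.** Is r negligible? At full pace the solid delivers 2.41 mM h⁻¹, and the substrate charged then needs 41.4 h, shorter than the 4.0 d allowed. But supply k5(cs5 − c(partner)) slows as c(partner) rises, and thinning substrate needs more partner. Setting supply equal to use, a rough step that ignores partner held in solution and holds while solid is left, and eliminating c(partner) gives the time to reach remainder r in ochre: T(r) = (one less r) × 41.4 h + τ × ln(one over r). Here τ is the tail time, the time in which substrate falls by a factor e with partner at its solubility, a pseudo-first-order time: 20.7 h. Racemisation, with relaxation half-life 0.321 h, is far quicker, so the share stands. A remainder of 6.25% gives T = 4.01 d, matching the run time, and a yield of 77.5%.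

**The catalyst.** But partner also destroys free catalyst. Taking c(partner) at half its solubility, I reckon that ochre's free catalyst ends at 67.3% and averages 83.6%, stretching τ to 24.7 h. Now a remainder of 10.0% gives T = 3.93 d, close to the run time. I commit to 74.4% for ochre, with grey and green higher because their bare τ, the one without catalyst loss, is shorter than ochre's, 17.4 h and 14.5 h.

**The forecast.** It puts left-handed product ahead, at 80.5% in ochre, 81.4% in grey and 81.9% in green, holding that “the loading only nudges the yield upward”. These figures lie near what the reaction taken through to completion gives, and its ochre value is higher than mine.

**The result.** Left-handed product leads, at 72.1% in ochre, 75.1% in grey and 77.6% in green. Ochre ends with 12.6% of substrate, which T(r) with bare τ reads as 3.30 d, less than the run time. A neighbour of ochre, charged with 0.36 mol% of free catalyst, has a bare τ of 12.1 h. It ends with 3.80% of substrate, which reads 3.31 d, level with ochre. At the end the neighbour's solid reagent stands at 0%, its partner at 0.0137 M and its left-handed product at 79.3%.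

(The numbers were set for the occasion; the run is a simulation.)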